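**Strategy**

Everything rests on closing the cyclohexene ring at its most hindered bond, C1–C6. The key step exploits two features of this ring: C1 is a gem-dimethyl carbon (a latent tertiary cation) and the substituents on C2 and C6 are cis (both equatorial in a chair). The precursor is an open-chain triene made by cleaving (R)-limonene oxide, whose isopropenyl group becomes C1 and whose stereocentre becomes C2. Hg(OTf)2 turns the isopropenyl group into a bridged mercurinium ion (a temporary C–Hg bond that blocks hydride shift at C2); the (E)-C5=C6 enoate attacks it, setting C6 and leaving the C4=C5 double bond. The same keto aldehyde supplies the acyclic end; two Wittig reactions with a C10 dialdehyde join the halves.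

Key step: step 4

Remark on numbering: atom labels in the text follow carotenoid numbering. C1 = ring C(CH3)2, C2 = ring CH carrying the hydroxymethylbutenyl chain, C3 = ring CH2, C4 = ring CH=, C5 = ring C(CH3)=, C6 = ring CH carrying the polyene, C7 onward = chain. Primed labels are used for the acyclic end (C1' = C(CH3)2OH, C2' = its stereocentre). Locants inside systematic names are IUPAC locants.

Assumption: commercial (+)-limonene oxide is the (4R) compound of high enantiomeric purity; minor Z isomers from the olefinations are removed by chromatography or converge in the iodine equilibration of step 20.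

**Route**

Step 1
Reactants: 1 (4R)-limonene 1,2-oxide (cis/trans mixture at the epoxide)
Product: 2 (3R)-6-oxo-3-(prop-1-en-2-yl)heptanal
Conditions: H5IO6, THF/H2O, 0 °C → rt
Reagents that add atoms: water, O
Why: Periodic acid hydrolyses the epoxide to the diol and cleaves it in the same pot (Malaprade glycol cleavage), both epoxide isomers converge, and neither the isopropenyl group nor the stereocentre is involved.

Step 2
Reactants: 2 (3R)-6-oxo-3-(prop-1-en-2-yl)heptanal
Product: 3 ethyl (2E,5R)-2-methyl-8-oxo-5-(prop-1-en-2-yl)non-2-enoate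
Conditions: Ph3P=C(CH3)CO2Et, CH2Cl2, rt
Reagents that add atoms: ethyl 2-(triphenylphosphoranylidene)propanoate, CCOC(=O)C(C)=P(c1ccccc1)(c1ccccc1)c1ccccc1
Why: The stabilised ylide reacts only with the aldehyde (Wittig reaction), leaves the methyl ketone alone and should give the (E)-trisubstituted enoate that later becomes the C2 side chain.

Step 3
Reactants: 3 ethyl (2E,5R)-2-methyl-8-oxo-5-(prop-1-en-2-yl)non-2-enoate
Product: 4 diethyl (2E,5R,8E)-2,8-dimethyl-5-(prop-1-en-2-yl)deca-2,8-dienedioate
Conditions: (EtO)2P(O)CH2CO2Et, NaH, THF, 0 → 50 °C; chromatography to remove the 8Z isomer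
Reagents that add atoms: triethyl phosphonoacetate, CCOC(=O)CP(=O)(OCC)OCC
Why: Horner–Wadsworth–Emmons olefination of the methyl ketone should give mainly the (8E)-enoate, which installs C6 and C7; the stereocentre is remote and not acidic.

Step 4
Reactants: 4 diethyl (2E,5R,8E)-2,8-dimethyl-5-(prop-1-en-2-yl)deca-2,8-dienedioate
Product: 6 alkylmercury chloride of the cyclised diester (ethyl (1R,5R)-6-(chloromercuriomethyl)-5-[(2E)-4-ethoxy-3-methyl-4-oxobut-2-en-1-yl]-2,6-dimethylcyclohex-2-ene-1-carboxylate; both epimers at the CH2HgCl carbon), via alkylmercury triflate 5 (not isolated)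
Conditions: Hg(OTf)2 (mercury bis(trifluoromethanesulfonate)), PhNMe2, MeNO2, −20 °C; then sat. aq. NaCl
Reagents that add atoms: mercury bis(trifluoromethanesulfonate), FC(F)(F)S(=O)(=O)O[Hg]OS(=O)(=O)C(F)(F)F; sodium chloride, [Na+].[Cl-]
Why: Hg(OTf)2 adds reversibly to the 1,1-disubstituted C1=CH2 alkene, the bridged mercurinium ion is opened at its tertiary carbon C1 by C6 of the (E)-C5=C6 enoate, and the tertiary cation at C5 loses H-4 to the aniline to give the C4=C5 alkene and alkylmercury triflate 5, which brine converts into chloride 6. The closest known reactions are the Hg(OTf)2-induced olefin cyclisations of terpenoid polyenes and the acid cyclisation of geranic esters to alpha-cyclogeranates. The ring closes in a 6-endo-trig mode at the C5=C6 alkene with Markovnikov opening of the mercurinium ion, which forms the C1–C6 bond between the quaternary and the tertiary carbon. C6 is controlled by the C2 stereocentre through a chair transition state in which the C2 side chain is equatorial and the (E)-alkene holds the ester carbon C7 equatorial, so that C7 ends cis to the C2 side chain (6R beside 2R); the carbon bearing CH2HgCl becomes a stereocentre of no consequence that step 5 erases. C2 keeps its configuration because a bridged mercurinium ion, unlike a free tertiary cation, does not shift hydride from C2 or eliminate to the C1=C2 alkene. The step needs site selectivity (divalent mercury prefers the unhindered 1,1-disubstituted alkene over the two trisubstituted, electron-poor enoate alkenes), cis selectivity (equatorial substituents in the chair) and loss of H-4 instead of H-6 or a methyl proton (H-6 is shielded by the ester and the quaternary C1).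

Step 5
Reactants: 6 alkylmercury chloride of the cyclised diester
Product: 7 [(1R,5R)-5-[(2E)-4-hydroxy-3-methylbut-2-en-1-yl]-2,6,6-trimethylcyclohex-2-en-1-yl]methanol
Conditions: LiAlH4, THF, 0 °C → rt; aqueous NaOH work-up, filtration from elemental mercury
Reagents that add atoms: none
Why: LiAlH4 reduces both esters to primary alcohols and cleaves the carbon–mercury bond by hydride (reductive demercuration), which turns CH2HgCl into the second methyl on C1 and leaves C2 and C6 untouched.

Step 6
Reactants: 7 diol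
Product: 8 [(1R,5R)-5-[(2E)-4-{[tert-butyl(diphenyl)silyl]oxy}-3-methylbut-2-en-1-yl]-2,6,6-trimethylcyclohex-2-en-1-yl]methanol
Conditions: t-BuPh2SiCl (1.05 equiv), imidazole, CH2Cl2, −20 → 0 °C
Reagents that add atoms: tert-butyl(chloro)diphenylsilane, CC(C)(C)[Si](Cl)(c1ccccc1)c1ccccc1
Why: The bulky chlorosilane should select the unhindered allylic primary alcohol over the neopentyl-type CH2OH on C6, which is flanked by the quaternary C1 and by C5.

Step 7
Reactants: 8 mono-silyl ether
Product: 9 (1R,5R)-5-[(2E)-4-{[tert-butyl(diphenyl)silyl]oxy}-3-methylbut-2-en-1-yl]-2,6,6-trimethylcyclohex-2-ene-1-carbaldehyde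
Conditions: Dess–Martin periodinane, pyridine, CH2Cl2, 0 °C
Reagents that add atoms: none
Why: Dess–Martin oxidation under buffered, non-basic conditions should give the beta,gamma-unsaturated aldehyde without epimerising C6 or moving the C4=C5 double bond.

Step 8
Reactants: 9 aldehyde
Product: 10 ethyl (2E,4E)-5-[(1R,5R)-5-[(2E)-4-{[tert-butyl(diphenyl)silyl]oxy}-3-methylbut-2-en-1-yl]-2,6,6-trimethylcyclohex-2-en-1-yl]-3-methylpenta-2,4-dienoate
Conditions: (EtO)2P(O)CH2C(CH3)=CHCO2Et, LiN(SiMe3)2, THF, −78 → 0 °C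
Reagents that add atoms: triethyl 3-methyl-4-phosphonocrotonate, CCOC(=O)/C=C(\C)CP(=O)(OCC)OCC
Why: Horner–Wadsworth–Emmons reaction of the preformed lithium phosphonate (no free base) at low temperature adds the C5 unit with an (E)-C7=C8 bond and mainly an (E)-C9=C10 bond before C6 can enolise.

Step 9
Reactants: 10 dienoate
Product: 11 (2E,4E)-5-[(1R,5R)-5-[(2E)-4-{[tert-butyl(diphenyl)silyl]oxy}-3-methylbut-2-en-1-yl]-2,6,6-trimethylcyclohex-2-en-1-yl]-3-methylpenta-2,4-dien-1-ol
Conditions: i-Bu2AlH, CH2Cl2, −78 °C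
Reagents that add atoms: none
Why: i-Bu2AlH reduces the dienoate to the allylic alcohol by 1,2-reduction and leaves the silyl ether alone.

Step 10
Reactants: 11 dienol
Product: 12 [(2E,4E)-5-[(1R,5R)-5-[(2E)-4-{[tert-butyl(diphenyl)silyl]oxy}-3-methylbut-2-en-1-yl]-2,6,6-trimethylcyclohex-2-en-1-yl]-3-methylpenta-2,4-dien-1-yl]triphenylphosphonium bromide
Conditions: PPh3·HBr, CH2Cl2, 0 °C → rt
Reagents that add atoms: triphenylphosphine hydrobromide, [Br-].[PH+](c1ccccc1)(c1ccccc1)c1ccccc1
Why: The dienylic primary alcohol ionises under this mild acid and PPh3 traps the delocalised cation at its unhindered terminus C11 (standard Wittig salt formation of ionylidene-ethanol type alcohols), a process that leaves C6 and the silyl ether intact.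

Step 11
Reactants: 12 ring-end phosphonium bromide; 13 (2E,4E,6E)-2,7-dimethylocta-2,4,6-trienedial (3 equiv)
Product: 15 (2E,4E,6E,8E,10E,12E)-13-[(1R,5R)-5-[(2E)-4-{[tert-butyl(diphenyl)silyl]oxy}-3-methylbut-2-en-1-yl]-2,6,6-trimethylcyclohex-2-en-1-yl]-2,7,11-trimethyltrideca-2,4,6,8,10,12-hexaenal, via ylide 14 (not isolated)
Conditions: NaOMe, CH2Cl2/MeOH, 0 °C → rt; slow addition of the salt to excess 13
Reagents that add atoms: none
Why: Wittig reaction of the semi-stabilised ylide with one aldehyde group of the excess dialdehyde should give the mono-adduct with the C11=C12 bond, and any 11Z isomer converges in step 20.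

Step 12
Reactants: 2 (3R)-6-oxo-3-(prop-1-en-2-yl)heptanal
Product: 16 (5R)-8-methyl-5-(prop-1-en-2-yl)non-7-en-2-one
Conditions: i-PrPPh3 I, n-BuLi, THF, 0 °C; then 2, −78 → 0 °C
Reagents that add atoms: isopropyltriphenylphosphonium iodide, CC(C)[P+](c1ccccc1)(c1ccccc1)c1ccccc1.[I-]
Why: The hindered non-stabilised ylide olefinates the aldehyde much faster than the methyl ketone at low temperature (Wittig reaction) and so builds the prenyl group of the acyclic end.

Step 13
Reactants: 16 isopropenyl ketone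
Product: 17 (5R)-5-(2-hydroxypropan-2-yl)-8-methylnon-7-en-2-one
Conditions: Co(acac)2 (cobalt bis(acetylacetonate), cat.), PhSiH3, O2 (1 atm), THF, rt
Reagents that add atoms: dioxygen, O=O
Why: Mukaiyama hydration by hydrogen-atom transfer is Markovnikov and selects the 1,1-disubstituted alkene over the trisubstituted one, and the radical at C1' leaves the neighbouring stereocentre intact.

Step 14
Reactants: 17 hydroxy ketone
Product: 18 (3E,5S)-5-(2-hydroxypropan-2-yl)-8-methylnona-3,7-dien-2-one
Conditions: IBX (2.5 equiv), DMSO/toluene, 70 °C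
Reagents that add atoms: none
Why: IBX dehydrogenates the ketone through its more substituted enol (the methyl side has no beta-hydrogen) to the (E)-enone, does not oxidise the tertiary alcohol and, being non-basic, leaves the now allylic stereocentre C2' alone.

Step 15
Reactants: 18 enone
Product: 19 (4E,6S)-6-(2-hydroxypropan-2-yl)-3,9-dimethyldeca-1,4,8-trien-3-ol (both C3 epimers)
Conditions: CH2=CHMgBr (2.5 equiv), THF, −78 → 0 °C
Reagents that add atoms: vinylmagnesium bromide, C=C[Mg]Br
Why: 1,2-Addition of the vinyl Grignard reagent to the enone gives the bis-allylic tertiary alcohol, whose new carbinol centre is removed in the next step.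

Step 16
Reactants: 19 bis-allylic alcohol
Product: 20 [(2E,4E,6S)-6-(2-hydroxypropan-2-yl)-3,9-dimethyldeca-2,4,8-trien-1-yl]triphenylphosphonium bromide
Conditions: PPh3·HBr, MeOH/CH2Cl2, 0 °C → rt
Reagents that add atoms: triphenylphosphine hydrobromide, [Br-].[PH+](c1ccccc1)(c1ccccc1)c1ccccc1
Why: The bis-allylic alcohol ionises to a pentadienyl cation that PPh3 traps at its primary terminus (allylic transposition as in vinyl-ionol chemistry), while the saturated tertiary alcohol at C1' should not ionise under these conditions.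

Step 17
Reactants: 20 dienyl phosphonium bromide; 21 ethyl (2E)-3-methyl-4-oxobut-2-enoate
Product: 23 ethyl (2E,4E,6E,8E,10S)-10-(2-hydroxypropan-2-yl)-3,7,13-trimethyltetradeca-2,4,6,8,12-pentaenoate, via ylide 22 (not isolated)
Conditions: NaOEt, EtOH/CH2Cl2, 0 °C → rt
Reagents that add atoms: none
Why: Wittig reaction of the semi-stabilised ylide with the aldehyde group of the C5 building block forms the C7'=C8' bond, and the ester carbonyl does not react.

Step 18
Reactants: 23 pentaenoate
Product: 24 (2E,4E,6E,8E,10S)-10-(2-hydroxypropan-2-yl)-3,7,13-trimethyltetradeca-2,4,6,8,12-pentaen-1-ol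
Conditions: i-Bu2AlH (3.5 equiv), CH2Cl2, −78 °C
Reagents that add atoms: none
Why: i-Bu2AlH reduces the conjugated ester to the allylic alcohol by 1,2-reduction, the free tertiary alcohol only consuming one equivalent.

Step 19
Reactants: 24 pentaenol
Product: 25 [(2E,4E,6E,8E,10S)-10-(2-hydroxypropan-2-yl)-3,7,13-trimethyltetradeca-2,4,6,8,12-pentaen-1-yl]triphenylphosphonium bromide
Conditions: PPh3·HBr, CH2Cl2/MeOH, 0 °C
Reagents that add atoms: triphenylphosphine hydrobromide, [Br-].[PH+](c1ccccc1)(c1ccccc1)c1ccccc1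
Why: Same Wittig salt formation as in step 10, the delocalised cation being trapped by PPh3 at the primary terminus C11'.

Step 20
Reactants: 15 ring-end C30 aldehyde; 25 acyclic C20 phosphonium bromide
Product: 27 tert-butyldiphenylsilyl ether of the target at the primary allylic hydroxyl, via ylide 26 (not isolated)
Conditions: NaOMe, CH2Cl2/MeOH, 0 °C → rt; then I2 (cat.), CH2Cl2, rt, diffuse light
Reagents that add atoms: none
Why: Wittig union of the two halves forms the C11'=C12' bond, and iodine-catalysed equilibration should converge the Z isomers formed here and carried from steps 8, 11 and 17 onto the thermodynamically favoured all-E polyene without touching the three sp3 stereocentres.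

Step 21
Reactants: 27 silyl ether of the target
Product: 28 target CNP0409952.1, (2R,6R,2'S)
Conditions: Bu4NF, THF, 0 °C → rt, dark, argon
Reagents that add atoms: none
Why: Fluoride cleaves the silyl ether under conditions that the polyene and both alcohols tolerate.

**Compound list**

1 | (4R)-limonene 1,2-oxide, (4R)-1-methyl-4-(prop-1-en-2-yl)-7-oxabicyclo[4.1.0]heptane, cis/trans mixture | CC12CC[C@H](CC1O2)C(C)=C | starting material
2 | (3R)-6-oxo-3-(prop-1-en-2-yl)heptanal | O=CC[C@@H](CCC(C)=O)C(C)=C | intermediate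
3 | ethyl (2E,5R)-2-methyl-8-oxo-5-(prop-1-en-2-yl)non-2-enoate | CCOC(=O)/C(C)=C/C[C@@H](CCC(C)=O)C(C)=C | intermediate
4 | diethyl (2E,5R,8E)-2,8-dimethyl-5-(prop-1-en-2-yl)deca-2,8-dienedioate | CCOC(=O)/C(C)=C/C[C@@H](CC/C(C)=C/C(=O)OCC)C(C)=C | intermediate
5 | alkylmercury triflate of the cyclised diester (CH2HgOTf in place of one C1 methyl, both epimers) | CCOC(=O)[C@@H]1C(C)=CC[C@H](C/C=C(\C)C(=O)OCC)C1(C)C[Hg]OS(=O)(=O)C(F)(F)F | intermediate (not isolated)
6 | ethyl (1R,5R)-6-(chloromercuriomethyl)-5-[(2E)-4-ethoxy-3-methyl-4-oxobut-2-en-1-yl]-2,6-dimethylcyclohex-2-ene-1-carboxylate, both epimers at the CH2HgCl carbon | CCOC(=O)[C@@H]1C(C)=CC[C@H](C/C=C(\C)C(=O)OCC)C1(C)C[Hg]Cl | intermediate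
7 | [(1R,5R)-5-[(2E)-4-hydroxy-3-methylbut-2-en-1-yl]-2,6,6-trimethylcyclohex-2-en-1-yl]methanol | OC[C@@H]1C(C)=CC[C@H](C/C=C(\C)CO)C1(C)C | intermediate
8 | [(1R,5R)-5-[(2E)-4-{[tert-butyl(diphenyl)silyl]oxy}-3-methylbut-2-en-1-yl]-2,6,6-trimethylcyclohex-2-en-1-yl]methanol | OC[C@@H]1C(C)=CC[C@H](C/C=C(\C)CO[Si](c2ccccc2)(c2ccccc2)C(C)(C)C)C1(C)C | intermediate
9 | (1R,5R)-5-[(2E)-4-{[tert-butyl(diphenyl)silyl]oxy}-3-methylbut-2-en-1-yl]-2,6,6-trimethylcyclohex-2-ene-1-carbaldehyde | O=C[C@@H]1C(C)=CC[C@H](C/C=C(\C)CO[Si](c2ccccc2)(c2ccccc2)C(C)(C)C)C1(C)C | intermediate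
10 | ethyl (2E,4E)-5-[(1R,5R)-5-[(2E)-4-{[tert-butyl(diphenyl)silyl]oxy}-3-methylbut-2-en-1-yl]-2,6,6-trimethylcyclohex-2-en-1-yl]-3-methylpenta-2,4-dienoate | CCOC(=O)/C=C(C)/C=C/[C@@H]1C(C)=CC[C@H](C/C=C(\C)CO[Si](c2ccccc2)(c2ccccc2)C(C)(C)C)C1(C)C | intermediate
11 | (2E,4E)-5-[(1R,5R)-5-[(2E)-4-{[tert-butyl(diphenyl)silyl]oxy}-3-methylbut-2-en-1-yl]-2,6,6-trimethylcyclohex-2-en-1-yl]-3-methylpenta-2,4-dien-1-ol | OC/C=C(C)/C=C/[C@@H]1C(C)=CC[C@H](C/C=C(\C)CO[Si](c2ccccc2)(c2ccccc2)C(C)(C)C)C1(C)C | intermediate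
12 | ring-end C20 triphenylphosphonium bromide (PPh3 on C11 of 11 in place of OH) | [Br-].c1ccccc1[P+](c1ccccc1)(c1ccccc1)C/C=C(C)/C=C/[C@@H]1C(C)=CC[C@H](C/C=C(\C)CO[Si](c2ccccc2)(c2ccccc2)C(C)(C)C)C1(C)C | intermediate
13 | (2E,4E,6E)-2,7-dimethylocta-2,4,6-trienedial | O=C/C(C)=C/C=C/C=C(C)/C=O | starting material
14 | ylide of 12 | c1ccccc1[P+](c1ccccc1)(c1ccccc1)[CH-]/C=C(C)/C=C/[C@@H]1C(C)=CC[C@H](C/C=C(\C)CO[Si](c2ccccc2)(c2ccccc2)C(C)(C)C)C1(C)C | intermediate (not isolated)
15 | (2E,4E,6E,8E,10E,12E)-13-[(1R,5R)-5-[(2E)-4-{[tert-butyl(diphenyl)silyl]oxy}-3-methylbut-2-en-1-yl]-2,6,6-trimethylcyclohex-2-en-1-yl]-2,7,11-trimethyltrideca-2,4,6,8,10,12-hexaenal | O=C/C(C)=C/C=C/C=C(C)/C=C/C=C(C)/C=C/[C@@H]1C(C)=CC[C@H](C/C=C(\C)CO[Si](c2ccccc2)(c2ccccc2)C(C)(C)C)C1(C)C | intermediate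
16 | (5R)-8-methyl-5-(prop-1-en-2-yl)non-7-en-2-one | CC(C)=CC[C@@H](CCC(C)=O)C(C)=C | intermediate
17 | (5R)-5-(2-hydroxypropan-2-yl)-8-methylnon-7-en-2-one | CC(C)=CC[C@@H](CCC(C)=O)C(C)(C)O | intermediate
18 | (3E,5S)-5-(2-hydroxypropan-2-yl)-8-methylnona-3,7-dien-2-one | CC(C)=CC[C@@H](/C=C/C(C)=O)C(C)(C)O | intermediate
19 | (4E,6S)-6-(2-hydroxypropan-2-yl)-3,9-dimethyldeca-1,4,8-trien-3-ol, both C3 epimers | CC(C)=CC[C@@H](/C=C/C(C)(O)C=C)C(C)(C)O | intermediate
20 | [(2E,4E,6S)-6-(2-hydroxypropan-2-yl)-3,9-dimethyldeca-2,4,8-trien-1-yl]triphenylphosphonium bromide | CC(C)=CC[C@@H](/C=C/C(C)=C/C[P+](c1ccccc1)(c1ccccc1)c1ccccc1)C(C)(C)O.[Br-] | intermediate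
21 | ethyl (2E)-3-methyl-4-oxobut-2-enoate | CCOC(=O)/C=C(\C)C=O | starting material
22 | ylide of 20 | CC(C)=CC[C@@H](/C=C/C(C)=C/[CH-][P+](c1ccccc1)(c1ccccc1)c1ccccc1)C(C)(C)O | intermediate (not isolated)
23 | ethyl (2E,4E,6E,8E,10S)-10-(2-hydroxypropan-2-yl)-3,7,13-trimethyltetradeca-2,4,6,8,12-pentaenoate | CC(C)=CC[C@@H](/C=C/C(C)=C/C=C/C(C)=C/C(=O)OCC)C(C)(C)O | intermediate
24 | (2E,4E,6E,8E,10S)-10-(2-hydroxypropan-2-yl)-3,7,13-trimethyltetradeca-2,4,6,8,12-pentaen-1-ol | CC(C)=CC[C@@H](/C=C/C(C)=C/C=C/C(C)=C/CO)C(C)(C)O | intermediate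
25 | [(2E,4E,6E,8E,10S)-10-(2-hydroxypropan-2-yl)-3,7,13-trimethyltetradeca-2,4,6,8,12-pentaen-1-yl]triphenylphosphonium bromide | CC(C)=CC[C@@H](/C=C/C(C)=C/C=C/C(C)=C/C[P+](c1ccccc1)(c1ccccc1)c1ccccc1)C(C)(C)O.[Br-] | intermediate
26 | ylide of 25 | CC(C)=CC[C@@H](/C=C/C(C)=C/C=C/C(C)=C/[CH-][P+](c1ccccc1)(c1ccccc1)c1ccccc1)C(C)(C)O | intermediate (not isolated)
27 | tert-butyldiphenylsilyl ether of the target at the primary allylic hydroxyl | CC(C)=CC[C@@H](/C=C/C(C)=C/C=C/C(C)=C/C=C/C(C)=C/C=C/C=C(C)/C=C/C=C(C)/C=C/[C@@H]1C(C)=CC[C@H](C/C=C(\C)CO[Si](c2ccccc2)(c2ccccc2)C(C)(C)C)C1(C)C)C(C)(C)O | intermediate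
28 | target CNP0409952.1, (2R,6R,2'S) | CC(C)=CC[C@@H](/C=C/C(C)=C/C=C/C(C)=C/C=C/C(C)=C/C=C/C=C(C)/C=C/C=C(C)/C=C/[C@@H]1C(C)=CC[C@H](C/C=C(\C)CO)C1(C)C)C(C)(C)O | target

**Step count and risks**

Total step count: 21. Longest linear sequence: 13 steps (steps 1 to 11, then 20 and 21).

Steps most likely to fail:

Step 4. The mercurinium ion may be too weak an electrophile for the electron-poor C5=C6 alkene, so that the ring does not close. Proton loss may also go to the ring methyl and give the exocyclic alkene, or the chair preference may give too little of the cis isomer. The fallback generates the C1 cation by ionisation instead of by alkene activation. It sets out from 4: Mukaiyama hydration of the isopropenyl group (Co(acac)2, PhSiH3, O2, as in step 13) would give the tertiary alcohol diethyl (2E,5R,8E)-5-(2-hydroxypropan-2-yl)-2,8-dimethyldeca-2,8-dienedioate F1. SnCl4 in CH2Cl2 at −78 °C would ionise it and close the ring by the classical geranate-type cation–olefin cyclisation to the mercury-free diester ethyl (1R,5R)-5-[(2E)-4-ethoxy-3-methyl-4-oxobut-2-en-1-yl]-2,6,6-trimethylcyclohex-2-ene-1-carboxylate F2; the acidic medium would also move an exocyclic alkene into the ring. LiAlH4 would then reduce F2 to diol 7, where the route is rejoined. The price is a free tertiary cation, from which some hydride shift at C2 and hence some loss of enantiomeric purity must be expected.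

Step 14. The dehydrogenation of an unactivated open-chain ketone may stall at low conversion or be accompanied by oxidation at the allylic positions of the prenyl group. The fallback is a Saegusa–Ito oxidation and sets out from 17. Me3SiCl, NaI and Et3N in MeCN would give the bis-silyl compound (thermodynamic Z silyl enol ether and silylated tertiary alcohol) trimethyl{[(2Z,5S)-8-methyl-5-{2-[(trimethylsilyl)oxy]propan-2-yl}nona-2,7-dien-2-yl]oxy}silane F3. Pd(OAc)2 in MeCN would convert it into the enone (3E,5S)-8-methyl-5-{2-[(trimethylsilyl)oxy]propan-2-yl}nona-3,7-dien-2-one F4, and K2CO3 in MeOH would remove the remaining silyl ether to return 18.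

Step 16. The pentadienyl cation may be captured by the neighbouring tertiary hydroxyl (cyclic ether formation) or lose the proton at C2' (elimination, loss of the stereocentre) faster than PPh3 traps it. The fallback builds the same chain without a carbocation and sets out from 18. Horner–Wadsworth–Emmons reaction with triethyl phosphonoacetate and NaH would give ethyl (2E,4E,6S)-6-(2-hydroxypropan-2-yl)-3,9-dimethyldeca-2,4,8-trienoate F5. i-Bu2AlH would reduce it to (2E,4E,6S)-6-(2-hydroxypropan-2-yl)-3,9-dimethyldeca-2,4,8-trien-1-ol F6, and MnO2 would oxidise this to (2E,4E,6S)-6-(2-hydroxypropan-2-yl)-3,9-dimethyldeca-2,4,8-trienal F7. A second Horner–Wadsworth–Emmons reaction with the lithium salt of triethyl 3-methyl-4-phosphonocrotonate would give 23, where the route is rejoined.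

Further compounds
F1 | step 4 | diethyl (2E,5R,8E)-5-(2-hydroxypropan-2-yl)-2,8-dimethyldeca-2,8-dienedioate | CCOC(=O)/C(C)=C/C[C@@H](CC/C(C)=C/C(=O)OCC)C(C)(C)O
F2 | step 4 | ethyl (1R,5R)-5-[(2E)-4-ethoxy-3-methyl-4-oxobut-2-en-1-yl]-2,6,6-trimethylcyclohex-2-ene-1-carboxylate | CCOC(=O)[C@@H]1C(C)=CC[C@H](C/C=C(\C)C(=O)OCC)C1(C)C
F3 | step 14 | trimethyl{[(2Z,5S)-8-methyl-5-{2-[(trimethylsilyl)oxy]propan-2-yl}nona-2,7-dien-2-yl]oxy}silane | CC(C)=CC[C@@H](C/C=C(/C)O[Si](C)(C)C)C(C)(C)O[Si](C)(C)C
F4 | step 14 | (3E,5S)-8-methyl-5-{2-[(trimethylsilyl)oxy]propan-2-yl}nona-3,7-dien-2-one | CC(C)=CC[C@@H](/C=C/C(C)=O)C(C)(C)O[Si](C)(C)C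
F5 | step 16 | ethyl (2E,4E,6S)-6-(2-hydroxypropan-2-yl)-3,9-dimethyldeca-2,4,8-trienoate | CC(C)=CC[C@@H](/C=C/C(C)=C/C(=O)OCC)C(C)(C)O
F6 | step 16 | (2E,4E,6S)-6-(2-hydroxypropan-2-yl)-3,9-dimethyldeca-2,4,8-trien-1-ol | CC(C)=CC[C@@H](/C=C/C(C)=C/CO)C(C)(C)O
F7 | step 16 | (2E,4E,6S)-6-(2-hydroxypropan-2-yl)-3,9-dimethyldeca-2,4,8-trienal | CC(C)=CC[C@@H](/C=C/C(C)=C/C=O)C(C)(C)O
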